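**Plan** (labdane numbering: ring A = C1–C5, C10; ring B = C5–C10; C17 = exocyclic methylene carbon; side chain C11–C16)
1. Retrosynthetic cuts: side chain at C13–C16 (coupling), O–C16 (ester alkylation) and C13–C14 (Claisen); C8=C17 (Wittig); ring A at C3–C4; then C9–C11 (Michael) and C10–C1 (conjugate allylation).
2. Enabling feature: in ring B the oxygenated carbon C8 and C5 (which carries the gem-dimethyl carbon C4) are 1,4 to each other, so C4 can be tied to C7 in a cyclobutane. That is the pinane skeleton of (−)-verbenone, whose C4–C7 bond lies α,β to the C8 ketone and can break to a tertiary C4 cation.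
3. Forward: ring B is present in 1 from the start; C10 is made quaternary, C9 is alkylated, and ring A is closed last when the C4–C7 bond breaks and the C4 cation is caught by the allyl arm on C10; the side chain is finished afterwards.
4. Stereochemistry: C5 from verbenone; C10 by addition anti to the gem-dimethyl bridge (this fixes the trans ring fusion); C9 by equilibration; C13=C14 from a chelated (Z)-enol triflate coupled with retention; the ester stereocentre from (R)-2-methylbutanoic acid.

Key step: step 3

Remark: the target has the ent-labdane configuration (5R,9R,10R) and an (R)-2-methylbutanoyl group. Assumption: (1S,5S)-(−)-verbenone 1 and (2R)-2-methylbutanoic acid 16 are bought in enantiopure form.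

**Step 1**
Reactants: 1 (1S,5S)-(−)-verbenone; 2 allyltrimethylsilane
Product: 3 (1S,4S,5S)-4,6,6-trimethyl-4-(prop-2-en-1-yl)bicyclo[3.1.1]heptan-2-one
Conditions: TiCl4, CH2Cl2, −78 °C; then H2O
Reagents that add atoms: allyltrimethylsilane (2), C=CC[Si](C)(C)C
Why: Hosomi–Sakurai conjugate allylation, in which the allylsilane should attack the TiCl4-activated enone at the β-carbon C10 from the face opposite the gem-dimethyl bridge, setting the C10 quaternary centre with the allyl arm trans to C4.

**Step 2**
Reactants: 3 allyl ketone; 4 methyl acrylate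
Product: 6 methyl 3-[(1S,3R,4R,5R)-4,6,6-trimethyl-2-oxo-4-(prop-2-en-1-yl)bicyclo[3.1.1]heptan-3-yl]propanoate, via lithium C8–C9 enolate 5 (not isolated)
Conditions: LiN(iPr)2, THF, −78 °C; methyl acrylate, −78 °C; then AcOH
Reagents that add atoms: methyl acrylate (4), C=CC(=O)OC; lithium diisopropylamide, CC(C)N([Li])C(C)C (lithium stays only in 5)
Why: Michael addition of a lithium enolate, which can form only toward C9 because the other α-carbon C7 is a bridgehead, with the acceptor expected to enter anti to the gem-dimethyl bridge to give the shown C9 epimer (corrected in step 4).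

**Step 3**
Reactants: 6 bicyclic keto ester
Product: 7 methyl 3-[(1R,4aR,7R,8aR)-7-chloro-5,5,8a-trimethyl-2-oxodecahydronaphthalen-1-yl]propanoate (trans-fused, chloride equatorial at C2, side chain axial at C9)
Conditions: SnCl4 (2 equiv), CH2Cl2, −20 °C to 25 °C; then H2O
Reagents that add atoms: tin tetrachloride, Cl[Sn](Cl)(Cl)Cl
Why: Proposed new method: SnCl4 bound to the C8 carbonyl should heterolyse the strained C4–C7 cyclobutane bond to a tin enolate (C7=C8) and a tertiary C4 cation, which is attacked by the terminal carbon C3 of the allyl group on C10, and the secondary C2 cation so formed is quenched by chloride. The closest known reaction types are the Lewis acid-mediated opening of 4-aryl-6,6-dimethylbicyclo[3.1.1]heptan-2-ones, in which the same tertiary cation is caught by a phenol oxygen to close a gem-dimethyl pyran ring, and the Prins-type cation–alkene cyclisation that ends in an equatorial chloride; new here is capture by a carbon π-nucleophile. Ring A closes in the 6-endo-trig mode through a chair transition state with the C4 and C1 arms both equatorial on ring B. The ring-fusion centres C5 and C10 are not made here but are already fixed with the two arms trans, so only the trans-decalin can form, and the only new stereocentre, C2, should carry its chloride equatorial by anti addition across the alkene. The step needs attack at C3 and not C2, and ring closure before the cation is lost irreversibly: the first follows from the Markovnikov preference for a secondary over a primary cation, the second from proton loss and chloride capture at the tertiary centre being reversible under SnCl4 whereas C–C bond formation is not.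

**Step 4**
Reactants: 7 chloro keto ester
Product: 9 methyl 3-[(1S,4aR,8aR)-5,5,8a-trimethyl-2-oxodecahydronaphthalen-1-yl]propanoate (side chain equatorial), via dechlorinated axial C9 epimer 8 (not isolated)
Conditions: Bu3SnH, AIBN (cat.), PhMe, 100 °C; then NaOMe (cat.), MeOH, 25 °C
Reagents that add atoms: none
Why: Radical dehalogenation with Bu3SnH removes the helper chloride, and base-mediated enolisation then equilibrates C9 to the epimer with the equatorial side chain (cis to the C10 methyl), which avoids the 1,3-diaxial contacts of the axial chain.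

**Step 5**
Reactants: 9 keto ester; 10 methyltriphenylphosphonium bromide
Product: 11 methyl 3-[(1R,4aR,8aR)-5,5,8a-trimethyl-2-methylidenedecahydronaphthalen-1-yl]propanoate
Conditions: Ph3PCH3Br, KN(SiMe3)2, THF, 0 °C to 50 °C
Reagents that add atoms: methyltriphenylphosphonium bromide (10), C[P+](c1ccccc1)(c1ccccc1)c1ccccc1.[Br-]
Why: Wittig methylenation, in which the non-stabilised ylide should react with the ketone much faster than with the methyl ester, while C9 is already in its thermodynamically preferred configuration.

**Step 6**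
Reactants: 11 methyl ester; 12 tert-butyl acetate
Product: 13 tert-butyl 3-oxo-5-[(1R,4aR,8aR)-5,5,8a-trimethyl-2-methylidenedecahydronaphthalen-1-yl]pentanoate
Conditions: tert-butyl acetate, LiN(iPr)2, THF, −78 °C to −20 °C; then AcOH
Reagents that add atoms: tert-butyl acetate (12), CC(=O)OC(C)(C)C
Why: Crossed Claisen condensation, in which the lithium enolate of tert-butyl acetate acylates on the methyl ester and the product is shielded from further attack as its β-keto ester enolate.

**Step 7**
Reactants: 13 β-keto ester
Product: 15 tert-butyl (2Z)-3-{[(trifluoromethyl)sulfonyl]oxy}-5-[(1R,4aR,8aR)-5,5,8a-trimethyl-2-methylidenedecahydronaphthalen-1-yl]pent-2-enoate, via chelated sodium enolate 14 (not isolated)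
Conditions: NaH, Et2O, 0 °C; then Tf2O, −78 °C to 0 °C
Reagents that add atoms: trifluoromethanesulfonic anhydride, O=S(=O)(OS(=O)(=O)C(F)(F)F)C(F)(F)F; sodium hydride, [Na+].[H-] (sodium stays only in 14)
Why: O-Triflation of a β-keto ester enolate, where the sodium chelate holds the enolate oxygen cis to the ester carbonyl so that the (Z)-enol triflate should result.

**Step 8**
Reactants: 16 (2R)-2-methylbutanoic acid; 17 chloromethyl chlorosulfate
Product: 18 chloromethyl (2R)-2-methylbutanoate
Conditions: ClCH2OSO2Cl, NaHCO3, Bu4NHSO4 (cat.), CH2Cl2/H2O, 25 °C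
Reagents that add atoms: chloromethyl chlorosulfate (17), ClCOS(=O)(=O)Cl
Why: Carboxylate O-alkylation under phase-transfer conditions, in which the carboxylate displaces chlorosulfate and the α-stereocentre is not touched by the weak base.

**Step 9**
Reactants: 18 chloromethyl ester
Product: 19 iodomethyl (2R)-2-methylbutanoate
Conditions: NaI, acetone, 25 °C, dark
Reagents that add atoms: sodium iodide, [Na+].[I-]
Why: Finkelstein halide exchange, driven by precipitation of NaCl from acetone.

**Step 10**
Reactants: 19 iodomethyl ester; 15 (Z)-enol triflate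
Product: 21 tert-butyl (2Z)-3-({[(2R)-2-methylbutanoyl]oxy}methyl)-5-[(1R,4aR,8aR)-5,5,8a-trimethyl-2-methylidenedecahydronaphthalen-1-yl]pent-2-enoate, via acyloxymethylzinc iodide 20 (not isolated)
Conditions: Zn dust, THF, 15 °C; then 15, Pd(PPh3)4 (5 mol %), THF, 25 °C to 45 °C
Reagents that add atoms: zinc, [Zn] (zinc stays only in 20)
Why: Zinc insertion gives an α-acyloxyalkylzinc iodide that should undergo Negishi coupling with the enol triflate with retention of alkene geometry, so C16 ends cis to the ester carbon C15 (Z).

**Step 11**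
Reactants: 21 tert-butyl ester
Product: 23 (2Z)-3-({[(2R)-2-methylbutanoyl]oxy}methyl)-5-[(1R,4aR,8aR)-5,5,8a-trimethyl-2-methylidenedecahydronaphthalen-1-yl]pent-2-enoic acid (the target), via trimethylsilyl ester 22 (not isolated)
Conditions: TMSOTf, 2,6-lutidine, CH2Cl2, 0 °C; then H2O
Reagents that add atoms: trimethylsilyl trifluoromethanesulfonate, C[Si](C)(C)OS(=O)(=O)C(F)(F)F (silicon stays only in 22)
Why: Silyl triflate-mediated cleavage of the tert-butyl ester (loss of isobutene to the silyl ester, hydrolysed on work-up) avoids protic acid and should spare the exocyclic C8=C17 alkene and the second ester.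

**Compound list**
1 | (1S,5S)-4,6,6-trimethylbicyclo[3.1.1]hept-3-en-2-one, (−)-verbenone | O=C1[C@H]2C[C@H](C2(C)C)C(C)=C1 | starting material
2 | allyltrimethylsilane | C=CC[Si](C)(C)C | starting material
3 | (1S,4S,5S)-4,6,6-trimethyl-4-(prop-2-en-1-yl)bicyclo[3.1.1]heptan-2-one | O=C1[C@H]2C[C@H](C2(C)C)[C@@](C)(CC=C)C1 | intermediate
4 | methyl acrylate | C=CC(=O)OC | starting material
5 | lithium enolate of 3 (O–Li on C8, C8=C9) | [Li]OC=1[C@H]2C[C@H](C2(C)C)[C@@](C)(CC=C)C=1 | intermediate
6 | methyl 3-[(1S,3R,4R,5R)-4,6,6-trimethyl-2-oxo-4-(prop-2-en-1-yl)bicyclo[3.1.1]heptan-3-yl]propanoate | O=C1[C@H]2C[C@H](C2(C)C)[C@@](C)(CC=C)[C@H]1CCC(=O)OC | intermediate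
7 | methyl 3-[(1R,4aR,7R,8aR)-7-chloro-5,5,8a-trimethyl-2-oxodecahydronaphthalen-1-yl]propanoate | O=C1CC[C@@H]2C(C)(C)C[C@@H](Cl)C[C@@]2(C)[C@H]1CCC(=O)OC | intermediate
8 | methyl 3-[(1R,4aR,8aR)-5,5,8a-trimethyl-2-oxodecahydronaphthalen-1-yl]propanoate (axial side chain) | O=C1CC[C@@H]2C(C)(C)CCC[C@@]2(C)[C@H]1CCC(=O)OC | intermediate
9 | methyl 3-[(1S,4aR,8aR)-5,5,8a-trimethyl-2-oxodecahydronaphthalen-1-yl]propanoate (equatorial side chain) | O=C1CC[C@@H]2C(C)(C)CCC[C@@]2(C)[C@@H]1CCC(=O)OC | intermediate
10 | methyltriphenylphosphonium bromide | C[P+](c1ccccc1)(c1ccccc1)c1ccccc1.[Br-] | starting material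
11 | methyl 3-[(1R,4aR,8aR)-5,5,8a-trimethyl-2-methylidenedecahydronaphthalen-1-yl]propanoate | C=C1CC[C@@H]2C(C)(C)CCC[C@@]2(C)[C@@H]1CCC(=O)OC | intermediate
12 | tert-butyl acetate | CC(=O)OC(C)(C)C | starting material
13 | tert-butyl 3-oxo-5-[(1R,4aR,8aR)-5,5,8a-trimethyl-2-methylidenedecahydronaphthalen-1-yl]pentanoate | C=C1CC[C@@H]2C(C)(C)CCC[C@@]2(C)[C@@H]1CCC(=O)CC(=O)OC(C)(C)C | intermediate
14 | sodium (Z)-enolate of 13 | C=C1CC[C@@H]2C(C)(C)CCC[C@@]2(C)[C@@H]1CC/C(O[Na])=C/C(=O)OC(C)(C)C | intermediate
15 | tert-butyl (2Z)-3-{[(trifluoromethyl)sulfonyl]oxy}-5-[(1R,4aR,8aR)-5,5,8a-trimethyl-2-methylidenedecahydronaphthalen-1-yl]pent-2-enoate | C=C1CC[C@@H]2C(C)(C)CCC[C@@]2(C)[C@@H]1CC/C(OS(=O)(=O)C(F)(F)F)=C/C(=O)OC(C)(C)C | intermediate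
16 | (2R)-2-methylbutanoic acid | CC[C@@H](C)C(=O)O | starting material
17 | chloromethyl chlorosulfate | ClCOS(=O)(=O)Cl | starting material
18 | chloromethyl (2R)-2-methylbutanoate | CC[C@@H](C)C(=O)OCCl | intermediate
19 | iodomethyl (2R)-2-methylbutanoate | CC[C@@H](C)C(=O)OCI | intermediate
20 | iodo({[(2R)-2-methylbutanoyl]oxy}methyl)zinc | CC[C@@H](C)C(=O)OC[Zn]I | intermediate
21 | tert-butyl (2Z)-3-({[(2R)-2-methylbutanoyl]oxy}methyl)-5-[(1R,4aR,8aR)-5,5,8a-trimethyl-2-methylidenedecahydronaphthalen-1-yl]pent-2-enoate | C=C1CC[C@@H]2C(C)(C)CCC[C@@]2(C)[C@@H]1CC/C(=C/C(=O)OC(C)(C)C)COC(=O)[C@H](C)CC | intermediate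
22 | trimethylsilyl ester of 23 | C=C1CC[C@@H]2C(C)(C)CCC[C@@]2(C)[C@@H]1CC/C(=C/C(=O)O[Si](C)(C)C)COC(=O)[C@H](C)CC | intermediate
23 | (2Z)-3-({[(2R)-2-methylbutanoyl]oxy}methyl)-5-[(1R,4aR,8aR)-5,5,8a-trimethyl-2-methylidenedecahydronaphthalen-1-yl]pent-2-enoic acid | C=C1CC[C@@H]2C(C)(C)CCC[C@@]2(C)[C@@H]1CC/C(=C/C(=O)O)COC(=O)[C@H](C)CC | target

**Step count:** 11 steps in total. Longest linear sequence: 9 steps (steps 1–7, 10, 11).

**Steps most likely to fail**

Step 3 (key step). Loss of a proton from the C4 cation, or its recapture by chloride, may outrun ring closure onto the weakly nucleophilic monosubstituted alkene, and hydride or methyl shifts may follow formation of the secondary C2 cation. The fallback sets out from 6 and comes back at 7, and separates bond cleavage from ring closure so that each stage is a known reaction on an isolated compound. Compound 6 is treated with HCl in acetic acid, the established way to open the cyclobutane of such bicyclo[3.1.1]heptan-2-ones, to give the tertiary chloride methyl 3-[(1R,2S,3S)-3-(2-chloropropan-2-yl)-2-methyl-6-oxo-2-(prop-2-en-1-yl)cyclohexyl]propanoate F1. F1 is then cyclised on its own by ZnCl2-catalysed addition of the tert-alkyl chloride across the terminal alkene (Lewis acid-catalysed alkyl chloride–alkene addition, driven by conversion of a tertiary into a secondary chloride) to give 7.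

Step 10. The α-acyloxyalkylzinc reagent may decompose or transfer slowly, and zerovalent palladium may ionise the allylic acyloxy group of the product once the triflate is used up. The fallback sets out from 15 and comes back at 21. A Migita–Kosugi–Stille coupling of 15 with (tributylstannyl)methanol (Pd(PPh3)4, LiCl, dioxane) gives the allylic alcohol tert-butyl (2Z)-3-(hydroxymethyl)-5-[(1R,4aR,8aR)-5,5,8a-trimethyl-2-methylidenedecahydronaphthalen-1-yl]pent-2-enoate F2, whose hydroxyl is a poor leaving group toward palladium. F2 is then esterified with 16 (DCC, DMAP, Steglich esterification) to give 21.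

Step 1. 1,2-Addition, or Lewis acid-induced opening of the strained ring of 1, may compete with conjugate addition at the hindered β-carbon. The fallback sets out from 1 and comes back at 3. Allylmagnesium bromide (CH2=CHCH2MgBr) adds 1,2 to the ketone anti to the gem-dimethyl bridge to give the tertiary allylic alcohol (1S,2S,5S)-4,6,6-trimethyl-2-(prop-2-en-1-yl)bicyclo[3.1.1]hept-3-en-2-ol F3. An anionic oxy-Cope rearrangement (KH, 18-crown-6, THF) then moves the allyl group suprafacially to C10 on the same face and gives 3 after protonation of the enolate.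

**Further compounds**
F1 | step 3 | methyl 3-[(1R,2S,3S)-3-(2-chloropropan-2-yl)-2-methyl-6-oxo-2-(prop-2-en-1-yl)cyclohexyl]propanoate | O=C1CC[C@H](C(C)(C)Cl)[C@@](C)(CC=C)[C@H]1CCC(=O)OC
F2 | step 10 | tert-butyl (2Z)-3-(hydroxymethyl)-5-[(1R,4aR,8aR)-5,5,8a-trimethyl-2-methylidenedecahydronaphthalen-1-yl]pent-2-enoate | C=C1CC[C@@H]2C(C)(C)CCC[C@@]2(C)[C@@H]1CC/C(=C/C(=O)OC(C)(C)C)CO
F3 | step 1 | (1S,2S,5S)-4,6,6-trimethyl-2-(prop-2-en-1-yl)bicyclo[3.1.1]hept-3-en-2-ol | O[C@]1(CC=C)[C@H]2C[C@H](C2(C)C)C(C)=C1
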